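Readings and results were computed on assumed constants; noise was put on by code.

Take 80.8% for the whole row: it is the selectivity, c(target)/(c(target) + c(side product)), pooled over the winter and dawn readings at 8.00 h and 20.0 h.

| setting | winter | dawn | maple | alder | ash | elm |
|---|---|---|---|---|---|---|
| substrate | 0.080 M | 0.71 M | 0.12 M | 0.25 M | 0.50 M | 1.0 M |
| remark | run made earlier | run made earlier |  |  |  |  |
| time |  |  | 40 h | 40 h | 40 h | 40 h |

| run | time / h | target / % | side product / % | substrate / % |
|---|---|---|---|---|
| winter | 1.50 | 19.8 | 5.0 | 45.4 |
| winter | 2.50 | 28.0 | 7.0 | 31.6 |
| winter | 4.00 | 35.5 | 8.3 | 20.4 |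
| winter | 8.00 | 45.9 | 10.9 | 8.5 |
| winter | 12.0 | 49.7 | 12.6 | 3.4 |
| winter | 20.0 | 53.0 | 13.0 | 0.9 |
| dawn | 1.33 | 18.4 | 4.2 | 50.2 |
| dawn | 4.00 | 34.6 | 8.0 | 20.7 |
| dawn | 8.00 | 45.5 | 11.0 | 8.5 |
| dawn | 10.0 | 49.0 | 11.7 | 5.3 |
| dawn | 15.0 | 51.4 | 13.0 | 1.8 |
| dawn | 20.0 | 53.4 | 12.2 | 0.6 |

(scatter of a reading: 0.3 percentage points)

1. share of target in all that became target or side product for maple, alder, ash, elm, in this order
2. how that number moves from the first to the last of them (falls all the way / hardly changes / rises all the way / falls, then rises / rises, then falls)

- the numbers in the tables scatter with a standard deviation of 0.3 percentage points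
- "hardly changes" means that all values lie within two and a half points (for a concentration: within two and a half percent of the largest)

Turn the question round and ask what the readings would have to show for the row to leave the band of "hardly changes". First, selectivity would have to depend on concentration. Reckon it per run: the same readings give 80.5% in winter and 81.0% in dawn. That gap of 0.46 percentage points spans a factor of 8.88 in c(substrate) and stands inside the band. Maple, alder and ash lie within that span; elm, at 1.0 M, lies above it.

Second, substrate would have to remain to share out late. Count half-lives: between 8.00 h and 20.0 h the winter run reads 3.70 h, so the time from 20.0 h up to 40 h holds 5.41 of them. Send the 0.9% left in winter wholly to side product, and its share still reads 79.2%.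

Third, the third of the winter charge missing from the columns at 20.0 h would have to feed side product ahead of target. This condition stays open.

Commit to 80.8% for all four flasks. The forecast, slightly lower than this reckoning, gives 80.5% at each and the shape hardly changes, holding that the share “doesn't drift with conversion”.

The simulation gives 80.6%, 80.6%, 80.6% and 80.6%, shape hardly changes.

    substrate → target (k = 0.197 /h)
    substrate ⇌ dormant form (K = 0.470, k = 0.255 /h)
    substrate → side product (k = 0.0475 /h)
    substrate → intermediate A (k = 0.122 /h)
    intermediate B ⇌ intermediate C (K = 2.70, k = 0.0460 /h)
    intermediate A → intermediate B (k = 0.170 /h)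

In maple, the substrate half-life by the step to target is 3.5 h, shorter than the 15 h by the step to side product. The rate constant of the step to target over the sum of the two constants is 80.6%, which lies 0.2 points below the selectivity carried from the readings. Apply that selectivity to elm: of the 66.7% of target plus side product at 40.0 h, it assigns 53.9% to target, and elm holds 53.7%.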